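**Retrosynthetic overview**
- The target comes from selective 6-O-acetylation of the 6,8-diol acid. The tertiary C8 carbinol comes from methyl addition to a 6α-hydroxy-8-ketone. The C6 oxygen comes from conjugate borylation–oxidation of a cis-fused Δ6-en-8-one.
- Key disconnection: ring B (six-membered) comes from a cis-hydrindan-2-one. C7 is inserted between C8 and C6 by a 1,2-shift of C6 onto a diazo-derived carbon, and the sequence is carried on to the enone in the same flask.
- In the contracted ring, C10 and C5 are both β to the single C8 carbonyl. Ring A is therefore closed by a radical C4–C5 conjugate addition, which also forces the cis ring fusion.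
- The side chain is built by Michael addition of the C8–C9 enol silane to methyl vinyl ketone followed by HWE olefination. The quaternary C10 is set by asymmetric conjugate addition to 3-methylcyclopentenone.
- Ring order: the purchased five-membered proto-ring B comes first, then ring A, then expansion of ring B from five to six members.

Assumption: the SMILES is read literally, so H-5 and CH3-10 are cis (a cis-decalin; labdane numbering 5S,6S,8S,9S,10R). Labdane numbering is used throughout, and α means the face that carries CH3-10.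

**Step 1**
Reactants: 1 3-methylcyclopent-2-en-1-one; 2 5-bromo-2-methylpent-2-ene
Product: 5 (R)-trimethyl{[3-methyl-3-(4-methylpent-3-en-1-yl)cyclopent-1-en-1-yl]oxy}silane, via homoprenylmagnesium bromide 3 (not isolated), via bromomagnesium enolate 4 (not isolated)
Conditions: Mg, Et2O; Cu(OTf)2 (3 mol %), chiral imidazolinium NHC precursor (4 mol %), 1, Et2O, −30 °C; then TMSCl, Et3N, DMPU, −30 → 23 °C
Reagents that add atoms: chlorotrimethylsilane, C[Si](C)(C)Cl
Why: Cu–NHC-catalysed asymmetric conjugate addition of Grignard reagents to β-methyl enones is an established route to all-carbon quaternary centres; the ligand enantiomer is chosen to give (R)-C10, and silylation stores the regiodefined C8–C9 enolate.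

**Step 2**
Reactants: 5 (R)-enol silane; 6 but-3-en-2-one (methyl vinyl ketone)
Product: 8 (2S,3R)-3-methyl-3-(4-methylpent-3-en-1-yl)-2-(3-oxobutyl)cyclopentan-1-one, via silyl enol ether adduct 7 (not isolated)
Conditions: 6 (1.5 equiv), Tf2NH (1 mol %), CH2Cl2, −78 °C; then 1 M HCl, THF, 0 °C
Reagents that add atoms: none
Why: This Mukaiyama–Michael addition forms C9–C11 at the only enol carbon, and the enone approaches anti to the larger homoprenyl arm, so C11 ends cis to CH3-10 (this is also the thermodynamic 2,3-relation).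

**Step 3**
Reactants: 8 diketone
Product: 9 methyl (2E)-3-methyl-5-[(1S,2R)-2-methyl-2-(4-methylpent-3-en-1-yl)-5-oxocyclopentyl]pent-2-enoate
Conditions: (MeO)2P(O)CH2CO2Me, NaH, THF, 0 → 40 °C; Z isomer removed by chromatography
Reagents that add atoms: trimethyl phosphonoacetate, COC(=O)CP(=O)(OC)OC
Why: The Horner–Wadsworth–Emmons olefination takes the unhindered methyl ketone rather than the C8 ketone, which sits next to a tertiary carbon adjoining a quaternary one, and it gives mainly the E-enoate (about 6–8:1).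

**Step 4**
Reactants: 9 keto enoate
Product: 12 methyl (2E)-3-methyl-5-[(1S,5R)-5-methyl-5-(4-methylpent-3-en-1-yl)-2-oxocyclopent-3-en-1-yl]pent-2-enoate, via lithium enolate 10 (not isolated), via trimethylsilyl enol ether 11 (not isolated)
Conditions: LDA, TMSCl (internal quench), THF, −78 °C; crude 11, Pd(OAc)2 (10 mol %), O2 (1 atm), DMSO, 25–40 °C
Reagents that add atoms: none
Why: Kinetic deprotonation occurs at the C6 methylene and not at tertiary C9, and the Saegusa–Ito oxidation then gives the enone in which C5 has become a β-carbon.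

**Step 5**
Reactants: 12 cyclopentenone
Product: 13 methyl (2E)-3-methyl-5-[(1S,3aS,7aR)-4,4,7a-trimethyl-2-oxooctahydro-1H-inden-1-yl]pent-2-enoate
Conditions: Fe(acac)3 (20 mol %), PhSiH3 (2.5 equiv), EtOH, 60 °C, 0.02 M
Reagents that add atoms: none
Why: Fe–H hydrogen-atom transfer to the electron-rich trisubstituted alkene gives the tertiary C4 radical, which closes ring A by a 6-exo Giese addition to C5; the tether on C10 reaches only its own face, so H-5 ends cis to CH3-10.

**Step 6**
Reactants: 13 cis-hydrindan-2-one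
Product: 16 methyl (2E)-3-methyl-5-[(1S,4aS,8aR)-5,5,8a-trimethyl-2-oxo-1,2,4a,5,6,7,8,8a-octahydronaphthalen-1-yl]pent-2-enoate, via β-ketosilane 14 (not isolated), via enol silane 15 (not isolated)
Conditions: TMSCHN2 (1.3 equiv), Sc(OTf)3 (10 mol %), CH2Cl2, −40 → 23 °C; then Pd(OAc)2 (10 mol %), O2 (1 atm), DMSO, 50 °C (one flask)
Reagents that add atoms: (trimethylsilyl)diazomethane, C[Si](C)(C)C=[N+]=[N-]
Why: Proposed new method: this is a one-flask "homologative desaturation" of an α-branched, fused cyclopentanone, in which Sc(III) activates C8=O, TMSCHN2 adds, and the less substituted, less hindered C6H2 (not tertiary C9) migrates antiperiplanar to N2, a 1,2-shift that expands the ring from five to six members and leaves the cis fusion and C9 untouched; β-ketosilane 14 then undergoes a Sc-assisted 1,3-Brook shift to the regiodefined enol silane 15, which also blocks a second insertion, and Pd(II)/O2 eliminates β-H toward C6 to give the Δ6-enone; the closest known reactions are the Lewis-acid-catalysed, Tiffeneau–Demjanov-type TMSCHN2 homologation of cyclobutanones to enol silanes and the Saegusa–Ito oxidation, which have neither been combined nor shown on such cyclopentanones.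

**Step 7**
Reactants: 16 cis-octalenone
Product: 18 methyl (2E)-5-[(1S,4S,4aS,8aR)-4-hydroxy-5,5,8a-trimethyl-2-oxodecahydronaphthalen-1-yl]-3-methylpent-2-enoate, via 6α-pinacolboryl ketone 17 (not isolated)
Conditions: B2pin2 (1.1 equiv), CuCl (5 mol %), DPEphos (5 mol %), NaOt-Bu (7 mol %), MeOH (2 equiv), THF, 23 °C; then NaBO3·4H2O, THF–H2O, 23 °C
Reagents that add atoms: sodium perborate, [Na+].[O-]OB=O
Why: Cu-catalysed conjugate borylation attacks the cyclic disubstituted enone, not the β,β-disubstituted enoate, at C6 from the convex α face, trans to the quaternary C4 on neighbouring C5, and the C–B oxidation proceeds with retention to the 6α-alcohol.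

**Step 8**
Reactants: 18 6α-hydroxy-8-ketone
Product: 19 methyl (2E)-5-[(1S,2S,4S,4aS,8aR)-2,4-dihydroxy-2,5,5,8a-tetramethyldecahydronaphthalen-1-yl]-3-methylpent-2-enoate
Conditions: MeLi, CeCl3 (3 equiv each), THF, −78 °C; then H2O
Reagents that add atoms: methyllithium, [Li]C
Why: The organocerium 1,2-addition is non-basic (no retro-aldol, no E1cB) and spares the ester; the reagent enters from the convex α face because the β face of C8 is screened by the axial C1 methylene, giving 8α-CH3 and 8β-OH (the anti-1,3-diol).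

**Step 9**
Reactants: 19 diol ester
Product: 20 (2E)-5-[(1S,2S,4S,4aS,8aR)-2,4-dihydroxy-2,5,5,8a-tetramethyldecahydronaphthalen-1-yl]-3-methylpent-2-enoic acid
Conditions: LiOH, THF–MeOH–H2O, 50 °C; then 1 M HCl to pH 3, 0 °C
Reagents that add atoms: lithium hydroxide, [Li+].[OH-]
Why: Saponification (BAc2) is done before the acetate is introduced, the 1,3-diol has no base-labile position, and no stereocentre is affected.

**Step 10**
Reactants: 20 diol acid
Product: 22 (2E)-5-[(1S,2S,4S,4aS,8aR)-4-acetoxy-2-hydroxy-2,5,5,8a-tetramethyldecahydronaphthalen-1-yl]-3-methylpent-2-enoic acid, via mixed acetic anhydride 21 (not isolated)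
Conditions: Ac2O, pyridine, DMAP (5 mol %), 0 → 23 °C; then H2O–THF, 23 °C
Reagents that add atoms: acetic anhydride, CC(=O)OC(C)=O
Why: In this DMAP-catalysed acylation only the secondary 6-OH reacts while the tertiary 8-OH stays free, and the mixed anhydride formed at the acid is hydrolysed on aqueous work-up.

**Compound list**
1 | 3-methylcyclopent-2-en-1-one | CC1=CC(=O)CC1 | starting material
2 | 5-bromo-2-methylpent-2-ene | CC(C)=CCCBr | starting material
3 | (4-methylpent-3-en-1-yl)magnesium bromide | CC(C)=CCC[Mg]Br | intermediate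
4 | bromomagnesium (R)-3-methyl-3-(4-methylpent-3-en-1-yl)cyclopent-1-en-1-olate | Br[Mg]OC1=C[C@](C)(CCC=C(C)C)CC1 | intermediate
5 | (R)-trimethyl{[3-methyl-3-(4-methylpent-3-en-1-yl)cyclopent-1-en-1-yl]oxy}silane | C[Si](C)(C)OC1=C[C@](C)(CCC=C(C)C)CC1 | intermediate
6 | but-3-en-2-one | CC(=O)C=C | starting material
7 | (2S,3R)-3-methyl-3-(4-methylpent-3-en-1-yl)-2-[3-(trimethylsilyloxy)but-2-en-1-yl]cyclopentan-1-one (E/Z mixture) | O=C1CC[C@@](C)(CCC=C(C)C)[C@@H]1CC=C(C)O[Si](C)(C)C | intermediate
8 | (2S,3R)-3-methyl-3-(4-methylpent-3-en-1-yl)-2-(3-oxobutyl)cyclopentan-1-one | O=C1CC[C@@](C)(CCC=C(C)C)[C@@H]1CCC(C)=O | intermediate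
9 | methyl (2E)-3-methyl-5-[(1S,2R)-2-methyl-2-(4-methylpent-3-en-1-yl)-5-oxocyclopentyl]pent-2-enoate | O=C1CC[C@@](C)(CCC=C(C)C)[C@@H]1CC/C(C)=C/C(=O)OC | intermediate
10 | lithium C8–C6 enolate of 9 | [Li]OC1=CC[C@@](C)(CCC=C(C)C)[C@@H]1CC/C(C)=C/C(=O)OC | intermediate
11 | methyl (2E)-3-methyl-5-[(1S,5R)-5-methyl-5-(4-methylpent-3-en-1-yl)-2-(trimethylsilyloxy)cyclopent-2-en-1-yl]pent-2-enoate | C[Si](C)(C)OC1=CC[C@@](C)(CCC=C(C)C)[C@@H]1CC/C(C)=C/C(=O)OC | intermediate
12 | methyl (2E)-3-methyl-5-[(1S,5R)-5-methyl-5-(4-methylpent-3-en-1-yl)-2-oxocyclopent-3-en-1-yl]pent-2-enoate | O=C1C=C[C@@](C)(CCC=C(C)C)[C@@H]1CC/C(C)=C/C(=O)OC | intermediate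
13 | methyl (2E)-3-methyl-5-[(1S,3aS,7aR)-4,4,7a-trimethyl-2-oxooctahydro-1H-inden-1-yl]pent-2-enoate (cis-fused) | O=C1C[C@H]2C(C)(C)CCC[C@@]2(C)[C@@H]1CC/C(C)=C/C(=O)OC | intermediate
14 | methyl (2E)-3-methyl-5-[(1S,4aS,8aR)-5,5,8a-trimethyl-2-oxo-3-(trimethylsilyl)decahydronaphthalen-1-yl]pent-2-enoate (C-3 epimers) | O=C1C([Si](C)(C)C)C[C@H]2C(C)(C)CCC[C@@]2(C)[C@@H]1CC/C(C)=C/C(=O)OC | intermediate
15 | methyl (2E)-3-methyl-5-[(1S,4aS,8aR)-5,5,8a-trimethyl-2-(trimethylsilyloxy)-1,4,4a,5,6,7,8,8a-octahydronaphthalen-1-yl]pent-2-enoate | C[Si](C)(C)OC1=CC[C@H]2C(C)(C)CCC[C@@]2(C)[C@@H]1CC/C(C)=C/C(=O)OC | intermediate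
16 | methyl (2E)-3-methyl-5-[(1S,4aS,8aR)-5,5,8a-trimethyl-2-oxo-1,2,4a,5,6,7,8,8a-octahydronaphthalen-1-yl]pent-2-enoate | O=C1C=C[C@H]2C(C)(C)CCC[C@@]2(C)[C@@H]1CC/C(C)=C/C(=O)OC | intermediate
17 | methyl (2E)-3-methyl-5-[(1S,4S,4aS,8aR)-5,5,8a-trimethyl-2-oxo-4-(4,4,5,5-tetramethyl-1,3,2-dioxaborolan-2-yl)decahydronaphthalen-1-yl]pent-2-enoate | O=C1C[C@H](B3OC(C)(C)C(C)(C)O3)[C@H]2C(C)(C)CCC[C@@]2(C)[C@@H]1CC/C(C)=C/C(=O)OC | intermediate
18 | methyl (2E)-5-[(1S,4S,4aS,8aR)-4-hydroxy-5,5,8a-trimethyl-2-oxodecahydronaphthalen-1-yl]-3-methylpent-2-enoate | O[C@H]1CC(=O)[C@@H](CC/C(C)=C/C(=O)OC)[C@]2(C)CCCC(C)(C)[C@H]12 | intermediate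
19 | methyl (2E)-5-[(1S,2S,4S,4aS,8aR)-2,4-dihydroxy-2,5,5,8a-tetramethyldecahydronaphthalen-1-yl]-3-methylpent-2-enoate | O[C@H]1C[C@](C)(O)[C@@H](CC/C(C)=C/C(=O)OC)[C@]2(C)CCCC(C)(C)[C@H]12 | intermediate
20 | (2E)-5-[(1S,2S,4S,4aS,8aR)-2,4-dihydroxy-2,5,5,8a-tetramethyldecahydronaphthalen-1-yl]-3-methylpent-2-enoic acid | O[C@H]1C[C@](C)(O)[C@@H](CC/C(C)=C/C(=O)O)[C@]2(C)CCCC(C)(C)[C@H]12 | intermediate
21 | mixed anhydride of 22 with acetic acid | CC(=O)O[C@H]1C[C@](C)(O)[C@@H](CC/C(C)=C/C(=O)OC(C)=O)[C@]2(C)CCCC(C)(C)[C@H]12 | intermediate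
22 | (2E)-5-[(1S,2S,4S,4aS,8aR)-4-acetoxy-2-hydroxy-2,5,5,8a-tetramethyldecahydronaphthalen-1-yl]-3-methylpent-2-enoic acid | CC(=O)O[C@H]1C[C@](C)(O)[C@@H](CC/C(C)=C/C(=O)O)[C@]2(C)CCCC(C)(C)[C@H]12 | target

**Step count:** 10 steps in total. The longest linear sequence is also 10 steps (1 → 22).

**Steps most likely to fail**

Step 6 (the new step). Possible failures are partial migration of C9, an incomplete Brook shift, and inhibition of the palladium step by scandium or diazo residues. The fallback replaces the cationic 1,2-shift by a known radical ring expansion.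
- It sets out from 13. LDA/TMSCl at −78 °C gives the kinetic C8–C6 trimethylsilyl enol ether F1.
- Et2Zn/CH2I2 cyclopropanates only this electron-rich alkene, from the convex face, to give the siloxycyclopropane F2.
- FeCl3 in DMF cleaves the internal C8–C6 bond by β-scission to give the ring-expanded 6-chloro ketone F3.
- NaOAc in MeOH eliminates HCl, which returns to the route at 16.

Step 8. The two chair–chair forms of the cis-decalone are close in energy, so methyl could enter from the β face, and enolisation could compete. The fallback forms the C8–O bond on the open face instead of the C8–C bond, so its facial outcome is complementary.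
- It sets out from 18. Non-basic Lombardo methylenation (Zn, CH2Br2, TiCl4) gives the 8(17)-exocyclic alkene F4.
- Mukaiyama hydration (Co(acac)2, PhSiH3, O2, then P(OEt)3) of this 1,1-disubstituted alkene places OH at C8 from the accessible face and returns to the route at 19.

Step 5. The new C4–C5 bond lies between a quaternary centre and a carbon that adjoins another quaternary centre, so simple alkene reduction or enone reduction may win. The fallback separates radical generation from the hydrogen-atom-transfer chemistry.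
- It sets out from 12. Markovnikov addition of HBr (33 % in AcOH, CH2Cl2, −20 °C) gives the tertiary bromide F5.
- Slow addition of Bu3SnH/AIBN (benzene, 80 °C, classical tin-hydride Giese cyclisation) closes ring A and returns to the route at 13.

**Further compounds**
F1 | step 6 | methyl (2E)-3-methyl-5-[(1S,3aS,7aR)-4,4,7a-trimethyl-2-(trimethylsilyloxy)-3a,4,5,6,7,7a-hexahydro-1H-inden-1-yl]pent-2-enoate | C[Si](C)(C)OC1=C[C@H]2C(C)(C)CCC[C@@]2(C)[C@@H]1CC/C(C)=C/C(=O)OC
F2 | step 6 | siloxycyclopropane of F1 (CH2 bridging C8 and C6 on the α face) | C[Si](C)(C)O[C@]13C[C@@H]3[C@H]2C(C)(C)CCC[C@@]2(C)[C@@H]1CC/C(C)=C/C(=O)OC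
F3 | step 6 | methyl (2E)-5-[(1S,4aS,8aS)-4-chloro-5,5,8a-trimethyl-2-oxodecahydronaphthalen-1-yl]-3-methylpent-2-enoate (C-4 epimers) | O=C1CC(Cl)[C@H]2C(C)(C)CCC[C@@]2(C)[C@@H]1CC/C(C)=C/C(=O)OC
F4 | step 8 | methyl (2E)-5-[(1R,4S,4aS,8aS)-4-hydroxy-5,5,8a-trimethyl-2-methylidenedecahydronaphthalen-1-yl]-3-methylpent-2-enoate | O[C@H]1CC(=C)[C@@H](CC/C(C)=C/C(=O)OC)[C@]2(C)CCCC(C)(C)[C@H]12
F5 | step 5 | methyl (2E)-5-[(1S,5R)-5-(4-bromo-4-methylpentyl)-5-methyl-2-oxocyclopent-3-en-1-yl]-3-methylpent-2-enoate | O=C1C=C[C@@](C)(CCCC(C)(C)Br)[C@@H]1CC/C(C)=C/C(=O)OC
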